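**Retrosynthetic overview**

1. Target 30 ⇒ Stille coupling at C8 of ring A between the hexaphenol aryl iodide 24 and the (Z)-dienylstannane 29; 24 ⇒ its hexabenzyl ether 23.
2. 23 ⇒ ring C of the flavanone by enantioselective oxa-Michael closure of the alkylidene β-keto ester 21, the Knoevenagel union of the ring-A β-keto ester 20 with the dihydrobenzofuran aldehyde 15.
3. 15 ⇒ the dihydrofuran ring, made in one flask from the diarylmethane sulfoxide 10 and 4-(benzyloxy)benzaldehyde 11 by forming C2–C3 and O1–C7a; 10 ⇒ Andersen sulfinylation and Negishi benzylation of a bromo-iodo salicylaldehyde acetal.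
4. Enabling feature: C3 of the dihydrobenzofuran is a diarylmethine carbon between ring B (C3a) and the resorcinol ring, and C7a is the ring-B carbon ortho to it. A p-tolylsulfinyl group placed on C7a therefore acidifies C3–H, holds lithium, passes its chirality to C3 and then leaves when the aldehyde-derived alkoxide (O1–C2) attacks C7a.
5. Ring order: all benzene rings are bought; the dihydrofuran ring is formed first (step 6), ring C of the flavanone last (step 12).

Key step: step 6

Assumption 1: the sense of induction in step 6 is taken from the lithium-chelate model of ortho-sulfinyl benzyl carbanions, (R) at sulfur leading to (R) at C3; should the opposite sense hold, the commercial enantiomer of sulfinate 8 is used in step 5 and nothing else changes.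
Assumption 2: the quinidine-derived thiourea is taken to deliver the 2S flavanone in step 12; should it deliver 2R, its quinine-derived pseudo-enantiomer is used.

**Route**

Step 1
Reactants: 1 4-bromo-2-hydroxybenzaldehyde
Product: 2 4-bromo-2-hydroxy-5-iodobenzaldehyde
Conditions: N-iodosuccinimide, CF3CO2H (cat.), MeCN, 25 °C
Reagents that add atoms: N-iodosuccinimide, O=C1CCC(=O)N1I
Why: Electrophilic aromatic iodination should go to C5, which is para to the hydroxyl, meta to the formyl group and less hindered than C3 (flanked by OH and Br).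

Step 2
Reactants: 2 4-bromo-2-hydroxy-5-iodobenzaldehyde
Product: 3 2-(benzyloxy)-4-bromo-5-iodobenzaldehyde
Conditions: benzyl bromide, K2CO3, DMF, 25 °C
Reagents that add atoms: benzyl bromide, BrCc1ccccc1
Why: Williamson ether synthesis on the phenoxide protects the future 2'-hydroxyl of ring B.

Step 3
Reactants: 3 2-(benzyloxy)-4-bromo-5-iodobenzaldehyde
Product: 4 2-[2-(benzyloxy)-4-bromo-5-iodophenyl]-1,3-dioxolane
Conditions: ethylene glycol, p-TsOH (cat.), toluene, reflux, Dean–Stark
Reagents that add atoms: ethylene glycol, OCCO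
Why: Acid-catalysed acetalisation with azeotropic removal of water masks the aldehyde before the organolithium steps.

Step 4
Reactants: 4 2-[2-(benzyloxy)-4-bromo-5-iodophenyl]-1,3-dioxolane; 5 3,5-bis(benzyloxy)benzyl bromide
Product: 7 2-{2-(benzyloxy)-5-[3,5-bis(benzyloxy)benzyl]-4-bromophenyl}-1,3-dioxolane, via benzylzinc bromide 6 (not isolated)
Conditions: 5, Zn dust, LiCl, THF, 25 °C; then 4, Pd(PPh3)4 (3 mol %), THF, 25 °C
Reagents that add atoms: none
Why: Negishi cross-coupling of the benzylzinc reagent should occur only at C–I, because oxidative addition of zerovalent palladium to C–I is much faster than to C–Br at room temperature, so bromine stays for step 5.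

Step 5
Reactants: 7 2-{2-(benzyloxy)-5-[3,5-bis(benzyloxy)benzyl]-4-bromophenyl}-1,3-dioxolane; 8 (1S,2R,5S)-menthyl (R)-4-methylbenzenesulfinate
Product: 10 2-{2-(benzyloxy)-5-[3,5-bis(benzyloxy)benzyl]-4-[(R)-4-methylbenzenesulfinyl]phenyl}-1,3-dioxolane, via aryllithium 9 (not isolated)
Conditions: n-BuLi (1.0 equiv), THF, −78 °C; then transferred into 8 in THF, −78 °C; H2O
Reagents that add atoms: none
Why: Andersen sulfoxide synthesis: bromine–lithium exchange followed by substitution at sulfur of the menthyl sulfinate with inversion should set the sulfur stereocenter as R.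

Step 6
Reactants: 10 2-{2-(benzyloxy)-5-[3,5-bis(benzyloxy)benzyl]-4-[(R)-4-methylbenzenesulfinyl]phenyl}-1,3-dioxolane; 11 4-(benzyloxy)benzaldehyde
Product: 14 2-{(2R,3R)-6-(benzyloxy)-2-[4-(benzyloxy)phenyl]-3-[3,5-bis(benzyloxy)phenyl]-2,3-dihydro-1-benzofuran-5-yl}-1,3-dioxolane, via benzyllithium 12 (not isolated), via lithium alkoxide 13 (not isolated)
Conditions: LiN(i-Pr)2 (1.05 equiv), THF, −78 °C; 11, −78 °C; then DMPU, −78 → 25 °C; H2O
Reagents that add atoms: none
Why: Proposed new method: LiN(i-Pr)2 removes the doubly benzylic C3–H of 10 (made more acidic by the ortho sulfinyl group) to give benzyllithium 12 held in a six-membered chelate by the sulfinyl oxygen, 12 adds to the carbonyl carbon of 11 to form the C2–C3 bond, and the alkoxide oxygen of 13 then attacks the ring-B carbon that bears sulfur and expels p-toluenesulfenate through a Meisenheimer-type adduct, so that the O1–C7a bond and the dihydrofuran ring form in the same flask. The closest known reaction types are the stereoselective additions of ortho-sulfinyl benzyl carbanions to aldehydes and imines and the tandem imine addition/ipso-displacement of the sulfinyl group that gives indolines; an oxygen nucleophile and a diarylmethyl carbanion are new for this cascade. The ring closes by 5-exo attack of the alkoxide on the arene carbon (addition–elimination, intramolecular SNAr). C3 should be set by the sulfur stereocenter, because in the chelate the resorcinol ring points away from the sulfinyl group and the aldehyde is delivered on the lithium-bearing face opposite to the p-tolyl group; C2 should be set relative to C3, since the alkoxide diastereomers can interconvert by retro-addition and the transition state with the two aryl groups trans on the forming ring is the lower one. The step needs benzylic rather than ortho deprotonation (secured by the much higher acidity of the diarylmethane C–H), ipso attack at C7a (secured by the five-membered geometry and the sulfenate leaving group) and the trans isomer (a cis isomer, if formed, should converge to trans by acid-promoted ionisation of the C2–O bond, which leaves C3 untouched).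

Step 7
Reactants: 14 2-{(2R,3R)-6-(benzyloxy)-2-[4-(benzyloxy)phenyl]-3-[3,5-bis(benzyloxy)phenyl]-2,3-dihydro-1-benzofuran-5-yl}-1,3-dioxolane
Product: 15 (2R,3R)-6-(benzyloxy)-2-[4-(benzyloxy)phenyl]-3-[3,5-bis(benzyloxy)phenyl]-2,3-dihydro-1-benzofuran-5-carbaldehyde
Conditions: 1 M HCl, THF, 25 °C
Reagents that add atoms: water, O
Why: Mild acetal hydrolysis should free the aldehyde without touching the benzyl ethers or the two stereocenters.

Step 8
Reactants: 16 1-(2,4,6-trihydroxyphenyl)ethanone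
Product: 17 1-[2,4-bis(benzyloxy)-6-hydroxyphenyl]ethanone
Conditions: benzyl bromide (2.1 equiv), K2CO3, DMF, 25 °C
Reagents that add atoms: benzyl bromide, BrCc1ccccc1
Why: Selective Williamson etherification: two hydroxyls are alkylated and the one hydrogen-bonded to the ketone should remain free.

Step 9
Reactants: 17 1-[2,4-bis(benzyloxy)-6-hydroxyphenyl]ethanone
Product: 18 1-[4,6-bis(benzyloxy)-2-hydroxy-3-iodophenyl]ethanone
Conditions: N-iodosuccinimide, DMF, 0 °C
Reagents that add atoms: N-iodosuccinimide, O=C1CCC(=O)N1I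
Why: Electrophilic iodination of the phloroglucinol ring should go ortho to the free phenol (C3), the site flanked by OH and one benzyloxy group and not by two benzyloxy groups.

Step 10
Reactants: 18 1-[4,6-bis(benzyloxy)-2-hydroxy-3-iodophenyl]ethanone
Product: 20 tert-butyl 3-[4,6-bis(benzyloxy)-2-hydroxy-3-iodophenyl]-3-oxopropanoate, via dilithium enolate 19 (not isolated)
Conditions: LiN(SiMe3)2 (3.2 equiv), THF, −78 °C; Boc2O, −78 → 0 °C; 1 M HCl
Reagents that add atoms: di-tert-butyl dicarbonate, CC(C)(C)OC(=O)OC(=O)OC(C)(C)C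
Why: Claisen-type C-acylation of the ketone enolate gives the β-keto ester, and a carbonate formed at the phenoxide oxygen should be carried to carbon by a Baker–Venkataraman-type transfer.

Step 11
Reactants: 20 tert-butyl 3-[4,6-bis(benzyloxy)-2-hydroxy-3-iodophenyl]-3-oxopropanoate; 15 (2R,3R)-6-(benzyloxy)-2-[4-(benzyloxy)phenyl]-3-[3,5-bis(benzyloxy)phenyl]-2,3-dihydro-1-benzofuran-5-carbaldehyde
Product: 21 tert-butyl 2-[4,6-bis(benzyloxy)-2-hydroxy-3-iodobenzoyl]-3-{(2R,3R)-6-(benzyloxy)-2-[4-(benzyloxy)phenyl]-3-[3,5-bis(benzyloxy)phenyl]-2,3-dihydro-1-benzofuran-5-yl}prop-2-enoate (E/Z mixture)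
Conditions: piperidine (10 mol %), AcOH (10 mol %), toluene, 4 Å molecular sieves, 25 °C
Reagents that add atoms: none
Why: Knoevenagel condensation joins the two halves and gives the doubly activated alkene needed for the catalytic ring closure.

Step 12
Reactants: 21 alkylidene β-keto ester (E/Z mixture)
Product: 23 (2S)-5,7-bis(benzyloxy)-2-{(2R,3R)-6-(benzyloxy)-2-[4-(benzyloxy)phenyl]-3-[3,5-bis(benzyloxy)phenyl]-2,3-dihydro-1-benzofuran-5-yl}-8-iodo-2,3-dihydro-4H-chromen-4-one, via chromanone tert-butyl ester 22 (not isolated)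
Conditions: thiourea from 9-amino-9-deoxy-epi-quinidine and 3,5-bis(trifluoromethyl)phenyl isothiocyanate (10 mol %), toluene, −25 °C; then p-TsOH·H2O, 80 °C
Reagents that add atoms: none
Why: Enantioselective intramolecular oxa-Michael addition under a bifunctional cinchona thiourea (the thiourea binds the β-keto ester, the quinuclidine delivers the only free phenol to one face of the alkene and so sets C2 as S and places iodine at C8), followed by acid-promoted loss of isobutene and decarboxylation of the β-keto acid.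

Step 13
Reactants: 23 (2S)-hexabenzyl 8-iodoflavanone
Product: 24 (2S)-2-[(2R,3R)-3-(3,5-dihydroxyphenyl)-6-hydroxy-2-(4-hydroxyphenyl)-2,3-dihydro-1-benzofuran-5-yl]-5,7-dihydroxy-8-iodo-2,3-dihydro-4H-chromen-4-one
Conditions: BCl3, pentamethylbenzene, CH2Cl2, −78 °C; MeOH then H2O
Reagents that add atoms: none
Why: Lewis-acid debenzylation with a benzyl-cation scavenger should remove all six benzyl ethers at low temperature while sparing the aryl iodide and the ketone, which hydrogenolysis would not.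

Step 14
Reactants: 25 2-methylbut-1-en-3-yne
Product: 27 tributyl(3-methylbut-3-en-1-yn-1-yl)stannane, via lithium acetylide 26 (not isolated)
Conditions: n-BuLi, THF, −78 °C; Bu3SnCl, −78 → 25 °C
Reagents that add atoms: tributyltin chloride, CCCC[Sn](Cl)(CCCC)CCCC
Why: Deprotonation of the terminal alkyne and stannylation of the acetylide is a standard route to 1-stannylalkynes.

Step 15
Reactants: 27 tributyl(3-methylbut-3-en-1-yn-1-yl)stannane
Product: 29 tributyl[(1Z)-3-methylbuta-1,3-dien-1-yl]stannane, via stannyl alkenylzirconocene 28 (not isolated)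
Conditions: Cp2Zr(H)Cl, THF, 25 °C; then H2O
Reagents that add atoms: none
Why: Hydrozirconation of the 1-stannylalkyne adds Zr–H syn with zirconium on the tin-bearing carbon, and protonolysis of the C–Zr bond with retention should leave tin cis to the isopropenyl group (Z).

Step 16
Reactants: 24 (2S)-hexaphenol 8-iodoflavanone; 29 tributyl[(1Z)-3-methylbuta-1,3-dien-1-yl]stannane
Product: 30 (2S)-2-[(2R,3R)-3-(3,5-dihydroxyphenyl)-6-hydroxy-2-(4-hydroxyphenyl)-2,3-dihydro-1-benzofuran-5-yl]-5,7-dihydroxy-8-[(1Z)-3-methylbuta-1,3-dien-1-yl]-2,3-dihydro-4H-chromen-4-one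
Conditions: Pd2(dba)3 (5 mol %), AsPh3 (20 mol %), CuI (10 mol %), DMF, 40 °C, degassed, dark
Reagents that add atoms: none
Why: Stille coupling transfers the alkenyl group with retention of the Z geometry under neutral conditions that should tolerate free phenols, the flavanone stereocenter and the acid-sensitive diene.

**Compound list**

1 | 4-bromo-2-hydroxybenzaldehyde | O=Cc1ccc(Br)cc1O | starting material
2 | 4-bromo-2-hydroxy-5-iodobenzaldehyde | O=Cc1cc(I)c(Br)cc1O | intermediate
3 | 2-(benzyloxy)-4-bromo-5-iodobenzaldehyde | O=Cc1cc(I)c(Br)cc1OCc1ccccc1 | intermediate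
4 | 2-[2-(benzyloxy)-4-bromo-5-iodophenyl]-1,3-dioxolane | C1COC(O1)c1cc(I)c(Br)cc1OCc1ccccc1 | intermediate
5 | 3,5-bis(benzyloxy)benzyl bromide | BrCc1cc(OCc2ccccc2)cc(OCc2ccccc2)c1 | starting material
6 | [3,5-bis(benzyloxy)benzyl]zinc bromide | Br[Zn]Cc1cc(OCc2ccccc2)cc(OCc2ccccc2)c1 | intermediate
7 | 2-{2-(benzyloxy)-5-[3,5-bis(benzyloxy)benzyl]-4-bromophenyl}-1,3-dioxolane | C1COC(O1)c1cc(Cc2cc(OCc3ccccc3)cc(OCc3ccccc3)c2)c(Br)cc1OCc1ccccc1 | intermediate
8 | (1S,2R,5S)-menthyl (R)-4-methylbenzenesulfinate | Cc1ccc(cc1)[S@](=O)O[C@H]1C[C@@H](C)CC[C@@H]1C(C)C | starting material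
9 | aryllithium from 7 (lithium in place of bromine) | C1COC(O1)c1cc(Cc2cc(OCc3ccccc3)cc(OCc3ccccc3)c2)c([Li])cc1OCc1ccccc1 | intermediate
10 | 2-{2-(benzyloxy)-5-[3,5-bis(benzyloxy)benzyl]-4-[(R)-4-methylbenzenesulfinyl]phenyl}-1,3-dioxolane | C1COC(O1)c1cc(Cc2cc(OCc3ccccc3)cc(OCc3ccccc3)c2)c([S@](=O)c2ccc(C)cc2)cc1OCc1ccccc1 | intermediate
11 | 4-(benzyloxy)benzaldehyde | O=Cc1ccc(OCc2ccccc2)cc1 | starting material
12 | benzyllithium from 10 (lithiated at the diarylmethane carbon) | C1COC(O1)c1cc(C([Li])c2cc(OCc3ccccc3)cc(OCc3ccccc3)c2)c([S@](=O)c2ccc(C)cc2)cc1OCc1ccccc1 | intermediate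
13 | lithium alkoxide from addition of 12 to 11 | C1COC(O1)c1cc([C@@H](c2cc(OCc3ccccc3)cc(OCc3ccccc3)c2)[C@@H](O[Li])c2ccc(OCc3ccccc3)cc2)c([S@](=O)c2ccc(C)cc2)cc1OCc1ccccc1 | intermediate
14 | 2-{(2R,3R)-6-(benzyloxy)-2-[4-(benzyloxy)phenyl]-3-[3,5-bis(benzyloxy)phenyl]-2,3-dihydro-1-benzofuran-5-yl}-1,3-dioxolane | C1COC(O1)c1cc2c(cc1OCc1ccccc1)O[C@@H](c1ccc(OCc3ccccc3)cc1)[C@@H]2c1cc(OCc2ccccc2)cc(OCc2ccccc2)c1 | intermediate
15 | (2R,3R)-6-(benzyloxy)-2-[4-(benzyloxy)phenyl]-3-[3,5-bis(benzyloxy)phenyl]-2,3-dihydro-1-benzofuran-5-carbaldehyde | O=Cc1cc2c(cc1OCc1ccccc1)O[C@@H](c1ccc(OCc3ccccc3)cc1)[C@@H]2c1cc(OCc2ccccc2)cc(OCc2ccccc2)c1 | intermediate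
16 | 1-(2,4,6-trihydroxyphenyl)ethanone | CC(=O)c1c(O)cc(O)cc1O | starting material
17 | 1-[2,4-bis(benzyloxy)-6-hydroxyphenyl]ethanone | CC(=O)c1c(O)cc(OCc2ccccc2)cc1OCc1ccccc1 | intermediate
18 | 1-[4,6-bis(benzyloxy)-2-hydroxy-3-iodophenyl]ethanone | CC(=O)c1c(O)c(I)c(OCc2ccccc2)cc1OCc1ccccc1 | intermediate
19 | dilithium phenoxide-enolate of 18 | [Li]OC(=C)c1c(O[Li])c(I)c(OCc2ccccc2)cc1OCc1ccccc1 | intermediate
20 | tert-butyl 3-[4,6-bis(benzyloxy)-2-hydroxy-3-iodophenyl]-3-oxopropanoate | CC(C)(C)OC(=O)CC(=O)c1c(O)c(I)c(OCc2ccccc2)cc1OCc1ccccc1 | intermediate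
21 | tert-butyl 2-[4,6-bis(benzyloxy)-2-hydroxy-3-iodobenzoyl]-3-{(2R,3R)-6-(benzyloxy)-2-[4-(benzyloxy)phenyl]-3-[3,5-bis(benzyloxy)phenyl]-2,3-dihydro-1-benzofuran-5-yl}prop-2-enoate (E/Z mixture) | CC(C)(C)OC(=O)C(=Cc1cc2c(cc1OCc1ccccc1)O[C@@H](c1ccc(OCc3ccccc3)cc1)[C@@H]2c1cc(OCc2ccccc2)cc(OCc2ccccc2)c1)C(=O)c1c(O)c(I)c(OCc2ccccc2)cc1OCc1ccccc1 | intermediate
22 | tert-butyl (2S)-5,7-bis(benzyloxy)-2-{(2R,3R)-6-(benzyloxy)-2-[4-(benzyloxy)phenyl]-3-[3,5-bis(benzyloxy)phenyl]-2,3-dihydro-1-benzofuran-5-yl}-8-iodo-4-oxochromane-3-carboxylate (C3 epimers/enol) | CC(C)(C)OC(=O)C1[C@@H](c2cc3c(cc2OCc2ccccc2)O[C@@H](c2ccc(OCc4ccccc4)cc2)[C@@H]3c2cc(OCc3ccccc3)cc(OCc3ccccc3)c2)Oc2c(I)c(OCc3ccccc3)cc(OCc3ccccc3)c2C1=O | intermediate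
23 | (2S)-5,7-bis(benzyloxy)-2-{(2R,3R)-6-(benzyloxy)-2-[4-(benzyloxy)phenyl]-3-[3,5-bis(benzyloxy)phenyl]-2,3-dihydro-1-benzofuran-5-yl}-8-iodo-2,3-dihydro-4H-chromen-4-one | Ic1c(OCc2ccccc2)cc(OCc2ccccc2)c2c1O[C@H](c1cc3c(cc1OCc1ccccc1)O[C@@H](c1ccc(OCc4ccccc4)cc1)[C@@H]3c1cc(OCc3ccccc3)cc(OCc3ccccc3)c1)CC2=O | intermediate
24 | (2S)-2-[(2R,3R)-3-(3,5-dihydroxyphenyl)-6-hydroxy-2-(4-hydroxyphenyl)-2,3-dihydro-1-benzofuran-5-yl]-5,7-dihydroxy-8-iodo-2,3-dihydro-4H-chromen-4-one | Ic1c(O)cc(O)c2c1O[C@H](c1cc3c(cc1O)O[C@@H](c1ccc(O)cc1)[C@@H]3c1cc(O)cc(O)c1)CC2=O | intermediate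
25 | 2-methylbut-1-en-3-yne | C=C(C)C#C | starting material
26 | lithium 3-methylbut-3-en-1-yn-1-ide | C=C(C)C#C[Li] | intermediate
27 | tributyl(3-methylbut-3-en-1-yn-1-yl)stannane | C=C(C)C#C[Sn](CCCC)(CCCC)CCCC | intermediate
28 | chlorobis(cyclopentadienyl)[3-methyl-1-(tributylstannyl)buta-1,3-dien-1-yl]zirconium (Zr trans to isopropenyl) | C=C(C)/C=C(/[Zr](Cl)(C1C=CC=C1)C1C=CC=C1)[Sn](CCCC)(CCCC)CCCC | intermediate
29 | tributyl[(1Z)-3-methylbuta-1,3-dien-1-yl]stannane | C=C(C)/C=C\[Sn](CCCC)(CCCC)CCCC | intermediate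
30 | (2S)-2-[(2R,3R)-3-(3,5-dihydroxyphenyl)-6-hydroxy-2-(4-hydroxyphenyl)-2,3-dihydro-1-benzofuran-5-yl]-5,7-dihydroxy-8-[(1Z)-3-methylbuta-1,3-dien-1-yl]-2,3-dihydro-4H-chromen-4-one | C=C(C)/C=C\c1c(O)cc(O)c2c1O[C@H](c1cc3c(cc1O)O[C@@H](c1ccc(O)cc1)[C@@H]3c1cc(O)cc(O)c1)CC2=O | target

**Count and risks**

Total step count: 16. Longest linear sequence: 11 steps (steps 1–7, 11, 12, 13, 16).

Steps most likely to fail:

Step 6 (the new cascade). The alkoxide may not displace the sulfinyl group fast enough, so that retro-addition, a Truce–Smiles-type aryl shift in the regenerated carbanion or base-induced opening of the product ring outrun ring closure; facial selectivity at C3 may also be lower than the chelate model predicts. Fallback by known chemistry, setting out from 7 and returning at 14: lateral deprotonation of 7 with LiN(i-Pr)2 at −78 °C and addition of 11 would give the racemic bromo alcohol F1 as a mixture of diastereomers. Intramolecular Ullmann-type etherification (CuI, 1,10-phenanthroline, Cs2CO3, toluene, 110 °C) would close it to the racemic dihydrobenzofuran acetal F2, any cis isomer being brought to trans at C2 by a trace of CF3CO2H. The enantiomers of F2 would be separated by preparative chromatography on a chiral stationary phase, the (2R,3R) enantiomer being 14.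

Step 12. Uncatalysed ring closure during or after the Knoevenagel step, and acid-promoted opening and reclosure at C2 during the decarboxylation (the electron-rich ring B stabilises a benzylic cation), may erode the configuration at C2. Fallback, setting out from 18 and 15 and returning at 23: Claisen–Schmidt condensation (KOH, EtOH/THF, 25 °C) would give the chalcone F3, and NaOAc in refluxing EtOH would close it to 23 together with its C2 epimer F4. The two are diastereomers and would be separated by chromatography, F4 being returned to the NaOAc equilibration.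

Step 16. Oxidative addition at the doubly ortho-substituted, electron-rich C–I bond may be slow, and protodeiodination, Z to E isomerisation or cyclisation of the ortho-hydroxy diene may compete. Fallback, setting out from 24 and returning at 30: acetylation (Ac2O, pyridine, DMAP) would give the hexaacetate F5, and Sonogashira coupling with 25 (Pd(PPh3)2Cl2, CuI, Et3N, THF) the enyne F6. Z-selective semi-reduction of the conjugated alkyne (Zn dust activated with Cu(OAc)2 and AgNO3, MeOH/H2O) would give the diene hexaacetate F7, and mild deacetylation (NH4OAc, aqueous MeOH, 25 °C) would give 30.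

Further compounds
F1 | step 6 | racemic 1-[4-(benzyloxy)phenyl]-2-[4-(benzyloxy)-2-bromo-5-(1,3-dioxolan-2-yl)phenyl]-2-[3,5-bis(benzyloxy)phenyl]ethan-1-ol (diastereomer mixture) | OC(c1ccc(OCc2ccccc2)cc1)C(c1cc(OCc2ccccc2)cc(OCc2ccccc2)c1)c1cc(C2OCCO2)c(OCc2ccccc2)cc1Br
F2 | step 6 | racemic trans-2-{6-(benzyloxy)-2-[4-(benzyloxy)phenyl]-3-[3,5-bis(benzyloxy)phenyl]-2,3-dihydro-1-benzofuran-5-yl}-1,3-dioxolane | C1COC(O1)c1cc2c(cc1OCc1ccccc1)OC(c1ccc(OCc3ccccc3)cc1)C2c1cc(OCc2ccccc2)cc(OCc2ccccc2)c1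
F3 | step 12 | (2E)-1-[4,6-bis(benzyloxy)-2-hydroxy-3-iodophenyl]-3-{(2R,3R)-6-(benzyloxy)-2-[4-(benzyloxy)phenyl]-3-[3,5-bis(benzyloxy)phenyl]-2,3-dihydro-1-benzofuran-5-yl}prop-2-en-1-one | O=C(/C=C/c1cc2c(cc1OCc1ccccc1)O[C@@H](c1ccc(OCc3ccccc3)cc1)[C@@H]2c1cc(OCc2ccccc2)cc(OCc2ccccc2)c1)c1c(O)c(I)c(OCc2ccccc2)cc1OCc1ccccc1
F4 | step 12 | (2R)-epimer of 23 at C2 of the chromanone | Ic1c(OCc2ccccc2)cc(OCc2ccccc2)c2c1O[C@@H](c1cc3c(cc1OCc1ccccc1)O[C@@H](c1ccc(OCc4ccccc4)cc1)[C@@H]3c1cc(OCc3ccccc3)cc(OCc3ccccc3)c1)CC2=O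
F5 | step 16 | hexaacetate of 24 | Ic1c(OC(C)=O)cc(OC(C)=O)c2c1O[C@H](c1cc3c(cc1OC(C)=O)O[C@@H](c1ccc(OC(C)=O)cc1)[C@@H]3c1cc(OC(C)=O)cc(OC(C)=O)c1)CC2=O
F6 | step 16 | hexaacetate of the 8-(3-methylbut-3-en-1-yn-1-yl) flavanone | C=C(C)C#Cc1c(OC(C)=O)cc(OC(C)=O)c2c1O[C@H](c1cc3c(cc1OC(C)=O)O[C@@H](c1ccc(OC(C)=O)cc1)[C@@H]3c1cc(OC(C)=O)cc(OC(C)=O)c1)CC2=O
F7 | step 16 | hexaacetate of 30 | C=C(C)/C=C\c1c(OC(C)=O)cc(OC(C)=O)c2c1O[C@H](c1cc3c(cc1OC(C)=O)O[C@@H](c1ccc(OC(C)=O)cc1)[C@@H]3c1cc(OC(C)=O)cc(OC(C)=O)c1)CC2=O
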